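**Remark on the chemistry:** biogenetic numbering is used (guaiane carbons C1–C15, aromatic ring C1′–C6′, benzylic carbon C7′), in which the target is 7′R,4R,1R,7R,10R. The ligand antipodes in steps 3 and 18 are quoted from the required facial sense by analogy and would be exchanged if the first run showed the opposite sense.

## Analysis of the target

Target 31 is a guai-5-ene: a cyclopentane (C1–C5) fused through C1–C5 to a cycloheptene (C1, C5–C10) whose only alkene, C5=C6, is trisubstituted and exocyclic to the five-membered ring. C4 is quaternary and carries methyl C15 and the benzylic methine C7′. C7′ in turn bears an isobutyl group and a fully substituted 2,4,6-trihydroxy-3,5-diformylphenyl ring (C1′–C6′). There are five stereocentres. C7′ and C4 are neighbours across an exocyclic bond; C1 and C10 are neighbours with H-1 and H-10 on one face and the C10 methyl on the face of C15; C7 is cut off from the rest by C8–C9 and by the alkene. The sensitive groups are the diformylphloroglucinol, the tertiary homoallylic alcohol at C11 and the C5=C6 alkene, to which the C2′ phenol can add under acid to close a chroman (O–C2′–C1′–C7′–C4–C5). The hard part is the C7′–C4 pair: a benzylic stereocentre next to a quaternary one, with no ring of the target holding both. The strategy rests on the fact that the oxygen on C2′ and methyl C15 on C4 are linked through C1′ and C7′. Joining O and C15 as an ester therefore gives a dihydrocoumarin in which C7′ and C4 are adjacent atoms of one six-membered ring, so C7′ can dictate C4.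

## Retrosynthetic reasoning

**31 ⇒ 30 ⇒ 28.** The three phenolic O–H bonds and the two aryl–CHO bonds are made last, because the free diformylphloroglucinol is the least robust part of the molecule. In 30 every methoxy group is ortho or para to two formyl groups, so the O–CH3 bonds can be cut by a sulfur nucleophile under basic conditions that spare the alkene and the tertiary alcohol. The two formyl groups come from 28 by directed lithiation, since both free aryl positions lie between two methoxy groups and are equivalent by rotation of the 2,4,6-trimethoxyphenyl ring.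

**28 ⇒ 27.** The seven-membered ring is opened at its only alkene, C5=C6. The forward reaction is a ring-closing metathesis between a methylidene on C5 and a vinyl group on C7. It makes no stereocentre and needs no activating group that would later have to be removed.

**27 ⇒ 26 ⇒ 25 ⇒ 24 ⇒ 22.** C6–C7 is cut next: a vinyl nucleophile opening epoxide 26 at C7 with inversion delivers the C7 stereocentre, the C6 vinyl group and the C11 tertiary alcohol together. Epoxide 26 comes from the isopropylidene terminus of 25 by reagent-controlled epoxidation, which is necessary because C7 is too remote for substrate control. The C5 methylidene of 25 comes from ketone 24. The C7–C8 bond of 24 is an sp3–sp2 Suzuki bond from alkylborane 23, made by hydroboration of the vinyl group of 22.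

**22 ⇒ 19 + 21 (19 ⇐ 18, 21 ⇐ 20).** C1–C10 is cut as an iridium-catalysed branched allylation of silyl enol ether 19 with crotyl carbonate 21. C10 is exocyclic at this stage, so it is placed under ligand control, and C1, being α to the ketone, can be corrected by equilibration. A thermal [3,3] shift of a crotyl enol ether of 18 would make the same bond. It was not chosen as the main line, because there C10 would depend on a chair/boat preference next to quaternary C4.

**18 ⇒ 11.** This stretch contains no skeletal disconnection; it dismantles the tether. The lactone carbonyl of 11 becomes methyl C15 (hydride opening to 13, then radical deoxygenation via 15), the freed C2′ oxygen is capped as the third methyl ether (14), and the C5 carbinol is raised to the ketone (18). It is placed directly after the ring closure for two reasons. The aryl ester would not survive the organometallic, hydride and aqueous basic steps of the annulation. And a C15 radical is only safe while C5 is sp3; next to a carbonyl or alkene carbon it would migrate through a three-membered ring.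

**11 ⇒ 10.** The C4–C5 bond is cut, which opens the cyclopentane and removes the quaternary centre. In the forward direction, reduction of the C–Br bond of 10 gives a lactone enolate that adds to the tethered aldehyde. The gain is that C4 is formed on a flat enolate carbon whose two faces are differentiated by the isobutyl group on the neighbouring ring atom C7′.

**10 ⇒ 9 ⇒ 8 ⇒ 5 + 7 (7 ⇐ 6).** The C–Br bond and the C3–C4 bond to the four-carbon chain are cut at the lactone α-carbon. Two successive enolate reactions of 5 install them, chain first and bromine second, so that the ring-closing bond of step 8 becomes the third and last bond at that carbon. Halide 7 is the iodide of commercial chloride 6.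

**5 ⇒ 4 ⇒ 3 ⇒ 1 + 2.** The C7′–H bond is cut as an asymmetric conjugate reduction of coumarin 4; this is the only stereocentre of the front half that needs a chiral reagent. The coumarin is the Pechmann product of 1 and 2, in which the symmetry of 1 removes any regiochemical question.

## Alternatives that were turned down

**Alternative 1: build the arene last by folding a polyketide chain on C4.**
- Disconnection: the aromatic ring itself is cut (C1′–C2′), leaving triketo ester A2 attached to the finished terpene through C7′ as a carbonyl.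
- Forward key step: Mg(OMe)2-mediated Claisen cyclisation of A2 (C6 of the chain onto the ester carbon) to acylphloroglucinol A1.
- For it: the phenols never need protection, the 2,4,6-oxygenation pattern is automatic, and the hindered carbonyl next to C4 disfavours the competing aldol folding. On protecting-group economy it is stronger than the chosen route, which spends one methylation and a triple demethylation.
- Against it: the whole guaiene with quaternary C4, C1, C7 and C10 must be made first by unrelated chemistry. A1 still lacks the isobutyl group and the C7′ configuration. These would have to be added at a ketone wedged between a quaternary carbon and a 2,6-dioxygenated ring, then the benzylic oxygen removed with facial control, with a free phenol able to add to C5=C6. Both formyl groups are also still missing.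
- Comparison: the chosen route sets C7′ first, on a flat coumarin by catalysis, and uses it to control C4; Alternative 1 leaves that centre to the end under weak control.

**Alternative 2: allenic Pauson–Khand reaction for both carbocycles.**
- Disconnection: C1–C5, C2–C3 and C3–C4, with C3 as the inserted carbonyl, back to allenyne A4.
- Forward key step: carbonylative [2+2+1] cyclisation of A4 under [Rh(CO)2Cl]2, engaging the distal allene bond, to dienone A3.
- For it: two rings and three C–C bonds in one step, C5=C6 delivered in place, and C7 and C10 taken from an open chain. In ring-forming economy it is clearly stronger than the chosen route, which needs two separate ring closures (steps 8 and 23) and a long chain build-up between them.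
- Against it: the C4 configuration would have to be carried as the axis of a trisubstituted allene and transferred faithfully. A3 has a C3 carbonyl and a C1=C2 alkene that the target lacks, so C1 would be set by a conjugate reduction on a cross-conjugated dienone, followed by deoxygenation next to quaternary C4. C7′ is only a silyloxymethyl group, so the aryl and isobutyl groups and the C7′ configuration would all be added late at a neopentyl position.
- Comparison: the chosen route is longer in the carbocycle but has the C7′–C4 relationship fixed by step 8 and never touches it again.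

**Alternative 3: aryne, terpene aldehyde and alkylzinc in one coupling.**
- Disconnection: C1′–C7′, C2′–O and C7′–CH2 in one operation, back to aldehyde A6 and ortho-silylaryl triflate A7.
- Forward key step: fluoride (CsF) releases 3,5-dimethoxybenzyne from A7; it adds the aldehyde of A6 across the triple bond to a benzoxete, which opens to an o-quinone methide that Zn(i-Bu)2 captures at C7′ to give phenol A5.
- For it: it is the most convergent plan, the C2′ oxygen arises automatically, and A5 is only formylation and deprotection away from the target. In convergency and in steps after the coupling it is stronger than the chosen route.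
- Against it: it presupposes the complete terpene aldehyde A6. The aldehyde sits on a quaternary carbon and is a poor partner for the [2+2] step, while the aryne can instead react with the trisubstituted alkene. The o-quinone methide is generated next to C5=C6 and can be trapped intramolecularly. The alkyl transfer to C7′ is steered only by the three carbon substituents of C4, which differ little in size.
- Comparison: the chosen route gives up convergency but forms C4 relative to C7′ inside a rigid six-membered ring, where the facial bias is large and predictable.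

Key step: step 8

## Route

**Step 1**
Reactants: 1 benzene-1,3,5-triol (phloroglucinol); 2 ethyl 5-methyl-3-oxohexanoate
Product: 3 5,7-dihydroxy-4-(2-methylpropyl)-2H-chromen-2-one
Conditions: CH3SO3H, 25 °C
Reagents that add atoms: none
Why: Pechmann condensation: acyl transfer to a phenol oxygen, ring closure of the ketone onto the adjacent ring carbon and dehydration give the coumarin; the three equivalent positions of 1 leave no regiochemical choice.

**Step 2**
Reactants: 3 5,7-dihydroxy-4-(2-methylpropyl)-2H-chromen-2-one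
Product: 4 5,7-dimethoxy-4-(2-methylpropyl)-2H-chromen-2-one
Conditions: MeI, K2CO3, acetone, 55 °C
Reagents that add atoms: iodomethane, CI
Why: Williamson O-methylation of both phenols; the lactone is stable to carbonate in acetone.

**Step 3**
Reactants: 4 5,7-dimethoxy-4-(2-methylpropyl)-2H-chromen-2-one
Product: 5 (4R)-5,7-dimethoxy-4-(2-methylpropyl)-3,4-dihydro-2H-chromen-2-one
Conditions: Cu(OAc)2·H2O (3 mol %), (S)-DTBM-SEGPHOS (3 mol %), (EtO)2MeSiH, t-BuOH, toluene, 0 °C
Reagents that add atoms: none
Why: Copper hydride-catalysed asymmetric 1,4-reduction of a β,β-disubstituted unsaturated lactone, a reaction known for coumarins; the ligand-bound hydride is delivered to the Si face of ring carbon C4 and sets C7′ (R). t-BuOH protonates the copper enolate so that the catalyst turns over before the lactone carbonyl is attacked.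

**Step 4**
Reactants: 6 4-chloro-1,1-dimethoxybutane
Product: 7 4-iodo-1,1-dimethoxybutane
Conditions: NaI, acetone, 56 °C
Reagents that add atoms: sodium iodide, [Na+].[I-]
Why: Finkelstein exchange driven by precipitation of NaCl; the iodide is needed for the enolate alkylation.

**Step 5**
Reactants: 5 (4R)-5,7-dimethoxy-4-(2-methylpropyl)-3,4-dihydro-2H-chromen-2-one; 7 4-iodo-1,1-dimethoxybutane
Product: 8 (3R,4R)-3-(4,4-dimethoxybutyl)-5,7-dimethoxy-4-(2-methylpropyl)-3,4-dihydro-2H-chromen-2-one (3,4-trans)
Conditions: LiHMDS, THF, −78 °C; 7, DMPU, −78 → −20 °C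
Reagents that add atoms: none
Why: Alkylation of the lactone lithium enolate; the iodide approaches C3 anti to the isobutyl group, which the peri methoxy group forces pseudoaxial, so the chain enters trans (this centre is made planar again in steps 6 and 8).

**Step 6**
Reactants: 8 (3R,4R)-3-(4,4-dimethoxybutyl)-5,7-dimethoxy-4-(2-methylpropyl)-3,4-dihydro-2H-chromen-2-one
Product: 9 (3R,4S)-3-bromo-3-(4,4-dimethoxybutyl)-5,7-dimethoxy-4-(2-methylpropyl)-3,4-dihydro-2H-chromen-2-one (Br trans to isobutyl)
Conditions: LiHMDS, THF, −78 → −40 °C; NBS, −78 °C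
Reagents that add atoms: N-bromosuccinimide, BrN1C(=O)CCC1=O
Why: Electrophilic bromination of the tetrasubstituted lactone enolate, again anti to isobutyl; the C–Br configuration has no consequence because step 8 passes through a planar enolate. The bromide formed has no antiperiplanar ring hydrogen, which disfavours loss of HBr to the coumarin.

**Step 7**
Reactants: 9 (3R,4S)-3-bromo-3-(4,4-dimethoxybutyl)-5,7-dimethoxy-4-(2-methylpropyl)-3,4-dihydro-2H-chromen-2-one
Product: 10 4-[(3R,4S)-3-bromo-5,7-dimethoxy-4-(2-methylpropyl)-2-oxo-3,4-dihydro-2H-chromen-3-yl]butanal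
Conditions: CF3CO2H–H2O (9:1), CH2Cl2, 0 °C
Reagents that add atoms: water, O
Why: Acid-catalysed hydrolysis of the dimethyl acetal; the tertiary α-bromo aryl lactone tolerates cold aqueous acid.

**Step 8**
Reactants: 10 4-[(3R,4S)-3-bromo-5,7-dimethoxy-4-(2-methylpropyl)-2-oxo-3,4-dihydro-2H-chromen-3-yl]butanal
Product: 11 (2′S,3S,4S)-2′-hydroxy-5,7-dimethoxy-4-(2-methylpropyl)spiro[chromane-3,1′-cyclopentan]-2-one
Conditions: SmI2 (2.5 equiv), THF, −78 °C, slow addition of 10 at high dilution; sat. aq. NH4Cl
Reagents that add atoms: none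
Why: Two one-electron transfers from divalent samarium cleave the C–Br bond, which is reduced much faster than an aliphatic aldehyde in THF without additive, and give the trivalent samarium enolate of the lactone under neutral conditions, so the aldehyde is neither enolised nor reduced. The enolate carbon (C4) then adds to the tethered aldehyde carbon (C5); the closest known reaction type is the SmI2-promoted intramolecular Reformatsky reaction of α-bromo esters with aldehydes. The cyclopentane closes in the 5-(enolexo)-exo-trig mode, which is favoured for a three-methylene tether. C4 is set by the substrate: the enolate is planar, so the C–Br configuration is lost, and the isobutyl group on C7′ stands pseudoaxial to avoid the peri methoxy group and the C3 substituent and covers one face. The aldehyde carbon therefore bonds to the opposite face, C5 ends trans and the chain carbon C3 cis to isobutyl, which is the 4R/7′R relationship of the target. C5 is set by samarium bridging the enolate and aldehyde oxygens in a closed transition state, which places the hydroxyl cis to the lactone carbonyl; this centre is removed in step 15. The step needs chemoselectivity (C–Br before CHO), intramolecular rather than intermolecular aldol addition, and facial selectivity; the first is secured by the α-carbonyl halide, the second by dilution and the five-membered closure, the third by the C7′ substituent.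

**Step 9**
Reactants: 11 (2′S,3S,4S)-2′-hydroxy-5,7-dimethoxy-4-(2-methylpropyl)spiro[chromane-3,1′-cyclopentan]-2-one
Product: 12 (2′S,3S,4S)-2′-{[tert-butyl(dimethyl)silyl]oxy}-5,7-dimethoxy-4-(2-methylpropyl)spiro[chromane-3,1′-cyclopentan]-2-one
Conditions: TBSOTf, 2,6-lutidine, CH2Cl2, 0 °C
Reagents that add atoms: tert-butyldimethylsilyl trifluoromethanesulfonate, CC(C)(C)[Si](C)(C)OS(=O)(=O)C(F)(F)F
Why: Silylation of the hindered secondary alcohol with a silyl triflate and a non-nucleophilic base; no alkoxide is formed, so retro-aldol opening of the β-hydroxy lactone is avoided.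

**Step 10**
Reactants: 12 (2′S,3S,4S)-2′-{[tert-butyl(dimethyl)silyl]oxy}-5,7-dimethoxy-4-(2-methylpropyl)spiro[chromane-3,1′-cyclopentan]-2-one
Product: 13 2-[(1R)-1-[(1R,2S)-2-{[tert-butyl(dimethyl)silyl]oxy}-1-(hydroxymethyl)cyclopentyl]-3-methylbutyl]-3,5-dimethoxyphenol
Conditions: LiAlH4, THF, 0 → 25 °C; aq. KNaC4H4O6
Reagents that add atoms: none
Why: Hydride reduction of the aryl lactone to the primary alcohol with release of the C2′ phenol; this cuts the tether at the C15–O bond and leaves the silyl ether and both stereocentres untouched.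

**Step 11**
Reactants: 13 2-[(1R)-1-[(1R,2S)-2-{[tert-butyl(dimethyl)silyl]oxy}-1-(hydroxymethyl)cyclopentyl]-3-methylbutyl]-3,5-dimethoxyphenol
Product: 14 [(1R,2S)-2-{[tert-butyl(dimethyl)silyl]oxy}-1-[(1R)-3-methyl-1-(2,4,6-trimethoxyphenyl)butyl]cyclopentyl]methanol
Conditions: MeI, K2CO3, acetone, 50 °C
Reagents that add atoms: iodomethane, CI
Why: Carbonate deprotonates only the phenol, so O-methylation is chemoselective over the aliphatic alcohol; the arene becomes a symmetrical 2,4,6-trimethoxyphenyl group.

**Step 12**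
Reactants: 14 [(1R,2S)-2-{[tert-butyl(dimethyl)silyl]oxy}-1-[(1R)-3-methyl-1-(2,4,6-trimethoxyphenyl)butyl]cyclopentyl]methanol
Product: 15 O-{[(1R,2S)-2-{[tert-butyl(dimethyl)silyl]oxy}-1-[(1R)-3-methyl-1-(2,4,6-trimethoxyphenyl)butyl]cyclopentyl]methyl} 1H-imidazole-1-carbothioate
Conditions: 1,1′-thiocarbonyldiimidazole, DMAP (cat.), ClCH2CH2Cl, 70 °C
Reagents that add atoms: 1,1′-thiocarbonyldiimidazole, S=C(n1ccnc1)n1ccnc1
Why: Thioacylation of the neopentyl primary alcohol under neutral conditions; because no alkoxide is generated, the neighbouring silyl group cannot migrate.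

**Step 13**
Reactants: 15 O-{[(1R,2S)-2-{[tert-butyl(dimethyl)silyl]oxy}-1-[(1R)-3-methyl-1-(2,4,6-trimethoxyphenyl)butyl]cyclopentyl]methyl} 1H-imidazole-1-carbothioate
Product: 16 tert-butyl(dimethyl){[(1S,2R)-2-methyl-2-[(1R)-3-methyl-1-(2,4,6-trimethoxyphenyl)butyl]cyclopentyl]oxy}silane
Conditions: n-Bu3SnH, 1,1′-azobis(cyclohexanecarbonitrile), xylenes, 140 °C
Reagents that add atoms: none
Why: Barton–McCombie deoxygenation: the stannyl radical adds to C=S, the C15–O bond fragments at high temperature and the primary radical is reduced by the stannane. C4 has no hydrogen for thermal elimination, and with C5 still sp3 the C15 radical has no rearrangement path, so the methyl group forms without the hindered displacement that a sulfonate route would need.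

**Step 14**
Reactants: 16 tert-butyl(dimethyl){[(1S,2R)-2-methyl-2-[(1R)-3-methyl-1-(2,4,6-trimethoxyphenyl)butyl]cyclopentyl]oxy}silane
Product: 17 (1S,2R)-2-methyl-2-[(1R)-3-methyl-1-(2,4,6-trimethoxyphenyl)butyl]cyclopentan-1-ol
Conditions: Bu4NF, THF, 50 °C
Reagents that add atoms: none
Why: Fluoride cleavage of the silyl ether; nothing else in the molecule responds to fluoride.

**Step 15**
Reactants: 17 (1S,2R)-2-methyl-2-[(1R)-3-methyl-1-(2,4,6-trimethoxyphenyl)butyl]cyclopentan-1-ol
Product: 18 (2R)-2-methyl-2-[(1S)-3-methyl-1-(2,4,6-trimethoxyphenyl)butyl]cyclopentan-1-one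
Conditions: Dess–Martin periodinane, CH2Cl2, 25 °C
Reagents that add atoms: none
Why: Dess–Martin oxidation of the secondary alcohol to the C5 ketone under neutral conditions; C4 is quaternary, so no centre can epimerise.

**Step 16**
Reactants: 18 (2R)-2-methyl-2-[(1S)-3-methyl-1-(2,4,6-trimethoxyphenyl)butyl]cyclopentan-1-one
Product: 19 trimethyl({(5R)-5-methyl-5-[(1R)-3-methyl-1-(2,4,6-trimethoxyphenyl)butyl]cyclopent-1-en-1-yl}oxy)silane
Conditions: Me3SiOTf, Et3N, CH2Cl2, 0 °C
Reagents that add atoms: trimethylsilyl trifluoromethanesulfonate, C[Si](C)(C)OS(=O)(=O)C(F)(F)F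
Why: Soft enolisation and O-silylation; only C1 carries α-hydrogens, so the enol ether forms regiospecifically.

**Step 17**
Reactants: 20 (2E)-but-2-en-1-ol
Product: 21 (2E)-but-2-en-1-yl methyl carbonate
Conditions: ClCO2Me, pyridine, CH2Cl2, 0 °C
Reagents that add atoms: methyl chloroformate, COC(Cl)=O
Why: O-acylation of the allylic alcohol with a chloroformate gives the leaving group for the allylation.

**Step 18**
Reactants: 19 trimethyl({(5R)-5-methyl-5-[(1R)-3-methyl-1-(2,4,6-trimethoxyphenyl)butyl]cyclopent-1-en-1-yl}oxy)silane; 21 (2E)-but-2-en-1-yl methyl carbonate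
Product: 22 (2R,5R)-5-[(2R)-but-3-en-2-yl]-2-methyl-2-[(1S)-3-methyl-1-(2,4,6-trimethoxyphenyl)butyl]cyclopentan-1-one
Conditions: [Ir(cod)Cl]2 (2 mol %), (Sa,S,S)-(1,1′-binaphthalene-2,2′-diyl) N,N-bis(1-phenylethyl)phosphoramidite (4 mol %), CsF, ZnF2, DME, 50 °C; then DBU, CH2Cl2, 25 °C
Reagents that add atoms: none
Why: Iridium-catalysed allylic alkylation of a fluoride-activated silyl enol ether: the crotyl iridium complex is attacked at its methyl-bearing terminus (branched product) and the ligand directs the enolate to the Re face of that carbon, so C10 is R by catalyst control. C1 forms anti to the large C7′ side chain on C4 and, being α to the ketone, is funnelled by DBU to the more stable arrangement with C10 trans to C7′ (1R).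

**Step 19**
Reactants: 22 (2R,5R)-5-[(2R)-but-3-en-2-yl]-2-methyl-2-[(1S)-3-methyl-1-(2,4,6-trimethoxyphenyl)butyl]cyclopentan-1-one
Product: 24 (2R,5R)-2-methyl-2-[(1S)-3-methyl-1-(2,4,6-trimethoxyphenyl)butyl]-5-[(2R)-6-methylhept-5-en-2-yl]cyclopentan-1-one, via B-alkyl-9-borabicyclononane adduct 23 (not isolated)
Conditions: 9-BBN, THF, 25 °C; then BrCH=C(CH3)2, Pd(dppf)Cl2 (5 mol %), Cs2CO3, DMF–H2O, 50 °C
Reagents that add atoms: 1-bromo-2-methylprop-1-ene, CC(C)=CBr; 9-borabicyclo[3.3.1]nonane (boron to 23 only, hydrogen to 24), [H]B1C2CCCC1CCC2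
Why: 9-BBN adds anti-Markovnikov to the monosubstituted alkene faster than it reduces the ketone flanked by quaternary C4; B-alkyl Suzuki–Miyaura coupling then transfers the primary alkyl group to the alkenyl bromide. The basic medium can only hold C1 at its thermodynamic configuration.

**Step 20**
Reactants: 24 (2R,5R)-2-methyl-2-[(1S)-3-methyl-1-(2,4,6-trimethoxyphenyl)butyl]-5-[(2R)-6-methylhept-5-en-2-yl]cyclopentan-1-one
Product: 25 2-[(1R)-3-methyl-1-[(1R,3R)-1-methyl-2-methylidene-3-[(2R)-6-methylhept-5-en-2-yl]cyclopentyl]butyl]-1,3,5-trimethoxybenzene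
Conditions: Cp2TiMe2, toluene, 75 °C
Reagents that add atoms: dimethyltitanocene, [CH3-].[CH3-].[Ti+4].c1cc[cH-]c1.c1cc[cH-]c1
Why: Carbonyl methylenation by the titanium methylidene released thermally from Cp2TiMe2; the reagent is non-basic, so the enolisable C1 centre is kept, and it is effective for ketones next to quaternary carbon.

**Step 21**
Reactants: 25 2-[(1R)-3-methyl-1-[(1R,3R)-1-methyl-2-methylidene-3-[(2R)-6-methylhept-5-en-2-yl]cyclopentyl]butyl]-1,3,5-trimethoxybenzene
Product: 26 (3R)-2,2-dimethyl-3-[(3R)-3-[(1R,3R)-3-methyl-2-methylidene-3-[(1R)-3-methyl-1-(2,4,6-trimethoxyphenyl)butyl]cyclopentyl]butyl]oxirane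
Conditions: D-fructose-derived ketone catalyst (1,2:4,5-di-O-isopropylidene-D-erythro-2,3-hexodiulo-2,6-pyranose, 30 mol %), Oxone (2KHSO5·KHSO4·K2SO4), K2CO3, Bu4NHSO4, MeCN–CH2(OMe)2/aq. Na2B4O7, 0 °C
Reagents that add atoms: potassium peroxymonosulfate, [K+].[O-]S(=O)(=O)OO
Why: Shi epoxidation: the chiral dioxirane reacts with the electron-rich trisubstituted alkene in preference to the hindered 1,1-disubstituted one and, through its spiro transition state, gives the (R)-epoxide at C7 under catalyst control, independent of the remote centres.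

**Step 22**
Reactants: 26 (3R)-2,2-dimethyl-3-[(3R)-3-[(1R,3R)-3-methyl-2-methylidene-3-[(1R)-3-methyl-1-(2,4,6-trimethoxyphenyl)butyl]cyclopentyl]butyl]oxirane
Product: 27 (3R,6R)-3-ethenyl-2-methyl-6-[(1R,3R)-3-methyl-2-methylidene-3-[(1R)-3-methyl-1-(2,4,6-trimethoxyphenyl)butyl]cyclopentyl]heptan-2-ol
Conditions: CH2=CHMgBr, CuI (20 mol %), THF, −30 → 0 °C; sat. aq. NH4Cl
Reagents that add atoms: vinylmagnesium bromide, C=C[Mg]Br
Why: Copper-catalysed Grignard opening of the epoxide by SN2 attack at the less substituted carbon C7 with inversion; one operation forms C6–C7, sets C7 (R) and frees the C11 tertiary alcohol.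

**Step 23**
Reactants: 27 (3R,6R)-3-ethenyl-2-methyl-6-[(1R,3R)-3-methyl-2-methylidene-3-[(1R)-3-methyl-1-(2,4,6-trimethoxyphenyl)butyl]cyclopentyl]heptan-2-ol
Product: 28 (1R,3aR,4R,7R)-7-(2-hydroxypropan-2-yl)-1,4-dimethyl-1-[(1R)-3-methyl-1-(2,4,6-trimethoxyphenyl)butyl]-1,2,3,3a,4,5,6,7-octahydroazulene
Conditions: second-generation Grubbs catalyst (H2IMes)(PCy3)Cl2Ru=CHPh (10 mol %), toluene, 80 °C, high dilution, argon sparge
Reagents that add atoms: none
Why: Ring-closing metathesis: the carbene loads on the unhindered C6 vinyl group and closes onto the C5 methylidene, forming the seven-membered ring and the trisubstituted C5=C6 alkene with loss of ethene. The free tertiary alcohol is tolerated and no stereocentre is touched.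

**Step 24**
Reactants: 28 (1R,3aR,4R,7R)-7-(2-hydroxypropan-2-yl)-1,4-dimethyl-1-[(1R)-3-methyl-1-(2,4,6-trimethoxyphenyl)butyl]-1,2,3,3a,4,5,6,7-octahydroazulene
Product: 30 5-[(1R)-1-[(1R,3aR,4R,7R)-7-(2-hydroxypropan-2-yl)-1,4-dimethyl-1,2,3,3a,4,5,6,7-octahydroazulen-1-yl]-3-methylbutyl]-2,4,6-trimethoxybenzene-1,3-dicarbaldehyde, via lithium hemiaminal alkoxide 29 (not isolated)
Conditions: n-BuLi (2.2 equiv), TMEDA, THF, 0 °C; DMF (1.1 equiv), −78 → 0 °C; n-BuLi (1.3 equiv), 0 °C; DMF, −78 → 25 °C; aq. NH4Cl
Reagents that add atoms: N,N-dimethylformamide, CN(C)C=O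
Why: Directed ortho-lithiation and formylation: each free aryl position lies between two methoxy groups and the two are equivalent by ring rotation, so the first formylation gives a single compound. The DMF adduct 29 masks the first aldehyde while the second position is lithiated and formylated, and the basic, acid-free conditions spare the alkene and the tertiary alcohol (carried as its alkoxide).

**Step 25**
Reactants: 30 5-[(1R)-1-[(1R,3aR,4R,7R)-7-(2-hydroxypropan-2-yl)-1,4-dimethyl-1,2,3,3a,4,5,6,7-octahydroazulen-1-yl]-3-methylbutyl]-2,4,6-trimethoxybenzene-1,3-dicarbaldehyde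
Product: 31 5-[(1R)-1-[(1R,3aR,4R,7R)-7-(2-hydroxypropan-2-yl)-1,4-dimethyl-1,2,3,3a,4,5,6,7-octahydroazulen-1-yl]-3-methylbutyl]-2,4,6-trihydroxybenzene-1,3-dicarbaldehyde (target)
Conditions: NaSEt (excess), DMF, 110 °C; then cold dilute aq. HCl
Reagents that add atoms: none
Why: Nucleophilic O-demethylation: every methoxy group is ortho or para to two formyl groups, so the thiolate attacks the methyl carbon by SN2 and the phenoxide leaves as a vinylogous carboxylate. The basic medium avoids acid-promoted addition of the C2′ phenol to C5=C6 and ionisation of the tertiary alcohol.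

## Compound list

1 | benzene-1,3,5-triol (phloroglucinol) | Oc1cc(O)cc(O)c1 | starting material
2 | ethyl 5-methyl-3-oxohexanoate | CCOC(=O)CC(=O)CC(C)C | starting material
3 | 5,7-dihydroxy-4-(2-methylpropyl)-2H-chromen-2-one | CC(C)CC1=CC(=O)Oc2cc(O)cc(O)c12 | intermediate
4 | 5,7-dimethoxy-4-(2-methylpropyl)-2H-chromen-2-one | CC(C)CC1=CC(=O)Oc2cc(OC)cc(OC)c12 | intermediate
5 | (4R)-5,7-dimethoxy-4-(2-methylpropyl)-3,4-dihydro-2H-chromen-2-one | CC(C)C[C@H]1c2c(OC)cc(OC)cc2OC(=O)C1 | intermediate
6 | 4-chloro-1,1-dimethoxybutane | COC(OC)CCCCl | starting material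
7 | 4-iodo-1,1-dimethoxybutane | COC(OC)CCCI | intermediate
8 | (3R,4R)-3-(4,4-dimethoxybutyl)-5,7-dimethoxy-4-(2-methylpropyl)-3,4-dihydro-2H-chromen-2-one | CC(C)C[C@H]1c2c(OC)cc(OC)cc2OC(=O)[C@@H]1CCCC(OC)OC | intermediate
9 | (3R,4S)-3-bromo-3-(4,4-dimethoxybutyl)-5,7-dimethoxy-4-(2-methylpropyl)-3,4-dihydro-2H-chromen-2-one | CC(C)C[C@H]1c2c(OC)cc(OC)cc2OC(=O)[C@@]1(Br)CCCC(OC)OC | intermediate
10 | 4-[(3R,4S)-3-bromo-5,7-dimethoxy-4-(2-methylpropyl)-2-oxo-3,4-dihydro-2H-chromen-3-yl]butanal | CC(C)C[C@H]1c2c(OC)cc(OC)cc2OC(=O)[C@@]1(Br)CCCC=O | intermediate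
11 | (2′S,3S,4S)-2′-hydroxy-5,7-dimethoxy-4-(2-methylpropyl)spiro[chromane-3,1′-cyclopentan]-2-one | CC(C)C[C@H]1c2c(OC)cc(OC)cc2OC(=O)[C@@]13CCC[C@@H]3O | intermediate
12 | (2′S,3S,4S)-2′-{[tert-butyl(dimethyl)silyl]oxy}-5,7-dimethoxy-4-(2-methylpropyl)spiro[chromane-3,1′-cyclopentan]-2-one | CC(C)C[C@H]1c2c(OC)cc(OC)cc2OC(=O)[C@@]13CCC[C@@H]3O[Si](C)(C)C(C)(C)C | intermediate
13 | 2-[(1R)-1-[(1R,2S)-2-{[tert-butyl(dimethyl)silyl]oxy}-1-(hydroxymethyl)cyclopentyl]-3-methylbutyl]-3,5-dimethoxyphenol | CC(C)C[C@@H](c1c(OC)cc(OC)cc1O)[C@@]2(CO)CCC[C@@H]2O[Si](C)(C)C(C)(C)C | intermediate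
14 | [(1R,2S)-2-{[tert-butyl(dimethyl)silyl]oxy}-1-[(1R)-3-methyl-1-(2,4,6-trimethoxyphenyl)butyl]cyclopentyl]methanol | CC(C)C[C@@H](c1c(OC)cc(OC)cc1OC)[C@@]2(CO)CCC[C@@H]2O[Si](C)(C)C(C)(C)C | intermediate
15 | O-{[(1R,2S)-2-{[tert-butyl(dimethyl)silyl]oxy}-1-[(1R)-3-methyl-1-(2,4,6-trimethoxyphenyl)butyl]cyclopentyl]methyl} 1H-imidazole-1-carbothioate | CC(C)C[C@@H](c1c(OC)cc(OC)cc1OC)[C@@]2(COC(=S)n3ccnc3)CCC[C@@H]2O[Si](C)(C)C(C)(C)C | intermediate
16 | tert-butyl(dimethyl){[(1S,2R)-2-methyl-2-[(1R)-3-methyl-1-(2,4,6-trimethoxyphenyl)butyl]cyclopentyl]oxy}silane | CC(C)C[C@@H](c1c(OC)cc(OC)cc1OC)[C@@]2(C)CCC[C@@H]2O[Si](C)(C)C(C)(C)C | intermediate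
17 | (1S,2R)-2-methyl-2-[(1R)-3-methyl-1-(2,4,6-trimethoxyphenyl)butyl]cyclopentan-1-ol | CC(C)C[C@@H](c1c(OC)cc(OC)cc1OC)[C@@]2(C)CCC[C@@H]2O | intermediate
18 | (2R)-2-methyl-2-[(1S)-3-methyl-1-(2,4,6-trimethoxyphenyl)butyl]cyclopentan-1-one | CC(C)C[C@@H](c1c(OC)cc(OC)cc1OC)[C@@]2(C)CCCC2=O | intermediate
19 | trimethyl({(5R)-5-methyl-5-[(1R)-3-methyl-1-(2,4,6-trimethoxyphenyl)butyl]cyclopent-1-en-1-yl}oxy)silane | CC(C)C[C@@H](c1c(OC)cc(OC)cc1OC)[C@@]2(C)CCC=C2O[Si](C)(C)C | intermediate
20 | (2E)-but-2-en-1-ol | C/C=C/CO | starting material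
21 | (2E)-but-2-en-1-yl methyl carbonate | COC(=O)OC/C=C/C | intermediate
22 | (2R,5R)-5-[(2R)-but-3-en-2-yl]-2-methyl-2-[(1S)-3-methyl-1-(2,4,6-trimethoxyphenyl)butyl]cyclopentan-1-one | CC(C)C[C@@H](c1c(OC)cc(OC)cc1OC)[C@@]2(C)CC[C@H]([C@H](C)C=C)C2=O | intermediate
23 | (2R,5R)-5-[(2R)-4-(9-borabicyclo[3.3.1]nonan-9-yl)butan-2-yl]-2-methyl-2-[(1S)-3-methyl-1-(2,4,6-trimethoxyphenyl)butyl]cyclopentan-1-one | CC(C)C[C@@H](c1c(OC)cc(OC)cc1OC)[C@@]2(C)CC[C@H]([C@H](C)CCB3C4CCCC3CCC4)C2=O | intermediate
24 | (2R,5R)-2-methyl-2-[(1S)-3-methyl-1-(2,4,6-trimethoxyphenyl)butyl]-5-[(2R)-6-methylhept-5-en-2-yl]cyclopentan-1-one | CC(C)C[C@@H](c1c(OC)cc(OC)cc1OC)[C@@]2(C)CC[C@H]([C@H](C)CCC=C(C)C)C2=O | intermediate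
25 | 2-[(1R)-3-methyl-1-[(1R,3R)-1-methyl-2-methylidene-3-[(2R)-6-methylhept-5-en-2-yl]cyclopentyl]butyl]-1,3,5-trimethoxybenzene | CC(C)C[C@@H](c1c(OC)cc(OC)cc1OC)[C@@]2(C)CC[C@H]([C@H](C)CCC=C(C)C)C2=C | intermediate
26 | (3R)-2,2-dimethyl-3-[(3R)-3-[(1R,3R)-3-methyl-2-methylidene-3-[(1R)-3-methyl-1-(2,4,6-trimethoxyphenyl)butyl]cyclopentyl]butyl]oxirane | CC(C)C[C@@H](c1c(OC)cc(OC)cc1OC)[C@@]2(C)CC[C@H]([C@H](C)CC[C@H]3OC3(C)C)C2=C | intermediate
27 | (3R,6R)-3-ethenyl-2-methyl-6-[(1R,3R)-3-methyl-2-methylidene-3-[(1R)-3-methyl-1-(2,4,6-trimethoxyphenyl)butyl]cyclopentyl]heptan-2-ol | CC(C)C[C@@H](c1c(OC)cc(OC)cc1OC)[C@@]2(C)CC[C@H]([C@H](C)CC[C@H](C=C)C(C)(C)O)C2=C | intermediate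
28 | (1R,3aR,4R,7R)-7-(2-hydroxypropan-2-yl)-1,4-dimethyl-1-[(1R)-3-methyl-1-(2,4,6-trimethoxyphenyl)butyl]-1,2,3,3a,4,5,6,7-octahydroazulene | CC(C)C[C@@H](c1c(OC)cc(OC)cc1OC)[C@@]1(C)CC[C@H]2C1=C[C@H](C(C)(C)O)CC[C@H]2C | intermediate
29 | dilithium salt of the mono-formyl DMF adduct of 28 (lithium α-(dimethylamino)benzyl alkoxide at C3′ and lithium C11 alkoxide; hemiaminal carbon not defined) | CC(C)C[C@@H](c1c(OC)cc(OC)c(C(O[Li])N(C)C)c1OC)[C@@]1(C)CC[C@H]2C1=C[C@H](C(C)(C)O[Li])CC[C@H]2C | intermediate
30 | 5-[(1R)-1-[(1R,3aR,4R,7R)-7-(2-hydroxypropan-2-yl)-1,4-dimethyl-1,2,3,3a,4,5,6,7-octahydroazulen-1-yl]-3-methylbutyl]-2,4,6-trimethoxybenzene-1,3-dicarbaldehyde | CC(C)C[C@@H](c1c(OC)c(C=O)c(OC)c(C=O)c1OC)[C@@]1(C)CC[C@H]2C1=C[C@H](C(C)(C)O)CC[C@H]2C | intermediate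
31 | 5-[(1R)-1-[(1R,3aR,4R,7R)-7-(2-hydroxypropan-2-yl)-1,4-dimethyl-1,2,3,3a,4,5,6,7-octahydroazulen-1-yl]-3-methylbutyl]-2,4,6-trihydroxybenzene-1,3-dicarbaldehyde | CC(C)C[C@@H](c1c(O)c(C=O)c(O)c(C=O)c1O)[C@@]1(C)CC[C@H]2C1=C[C@H](C(C)(C)O)CC[C@H]2C | target

## Step count and least certain steps

Total step count: 25. Longest linear sequence: 23 steps (1–3, 5–16, 18–25); steps 4 and 17 prepare 7 and 21.

**Step 8 (key step).** The most likely failure is that the hindered tetrasubstituted samarium enolate is protonated, or opens to a ketene phenoxide, before it reaches the aldehyde, or that the aldolate reverts by retro-aldol cleavage. Facial leakage is less likely because the isobutyl group sits directly over one face.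

**Step 3.** Two processes threaten it: further reduction of the aryl lactone by excess copper hydride, and weak face discrimination because the peri methoxy group crowds the β-carbon. The fallback gives up asymmetric catalysis. It sets out from 4: hydrogenation (H2, Pd/C) gives racemic 5,7-dimethoxy-4-(2-methylpropyl)-3,4-dihydro-2H-chromen-2-one F1, which is resolved by preparative chromatography on a chiral stationary phase, returning to the route at 5.

**Step 18.** The trisubstituted silyl enol ether may react sluggishly, the branched/linear selectivity of a crotyl electrophile may erode, or C1 may be over-allylated. The fallback is the sigmatropic route to the same bond and sets out from 18. Hydrazine gives [(2R)-2-methyl-2-[(1R)-3-methyl-1-(2,4,6-trimethoxyphenyl)butyl]cyclopentylidene]hydrazine F2. Iodine and tetramethylguanidine convert F2 into 2-[(1S)-1-[(1R)-2-iodo-1-methylcyclopent-2-en-1-yl]-3-methylbutyl]-1,3,5-trimethoxybenzene F3. Copper-catalysed C–O coupling (CuI, Cs2CO3, a phenanthroline ligand) with (2Z)-but-2-en-1-ol gives 2-[(1R)-1-[(1R)-2-{[(2Z)-but-2-en-1-yl]oxy}-1-methylcyclopent-2-en-1-yl]-3-methylbutyl]-1,3,5-trimethoxybenzene F4. Claisen rearrangement of F4 through a chair on the face away from the C7′ side chain returns to the route at 22.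

**Step 22.** SN2 attack at a secondary carbon next to the fully substituted epoxide carbon is slow, and magnesium halide can instead trigger rearrangement of the trisubstituted epoxide to a ketone. The fallback uses a slim sp nucleophile and sets out from 26. Lithium acetylide–ethylenediamine complex in DMSO gives (3R,6R)-3-ethynyl-2-methyl-6-[(1R,3R)-3-methyl-2-methylidene-3-[(1R)-3-methyl-1-(2,4,6-trimethoxyphenyl)butyl]cyclopentyl]heptan-2-ol F5. Semi-hydrogenation of F5 (H2, Pd/CaCO3 poisoned with Pb(OAc)2, quinoline) returns to the route at 27.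

**Step 23.** After loading on the vinyl group the carbene must close onto a methylidene flanked by quaternary C4 and tertiary C1; if that is slow, intermolecular metathesis and alkene migration take over. The fallback closes the same bond by carbonyl coupling and sets out from 27.
- Et3SiOTf and 2,6-lutidine give triethyl{[(3R,6R)-3-ethenyl-2-methyl-6-[(1R,3R)-3-methyl-2-methylidene-3-[(1R)-3-methyl-1-(2,4,6-trimethoxyphenyl)butyl]cyclopentyl]heptan-2-yl]oxy}silane F6.
- Cleavage of both alkenes of F6 with OsO4 (cat.) and NaIO4 gives (2S,5R)-5-[(1R,3R)-3-methyl-3-[(1S)-3-methyl-1-(2,4,6-trimethoxyphenyl)butyl]-2-oxocyclopentyl]-2-{2-[(triethylsilyl)oxy]propan-2-yl}hexanal F7.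
- McMurry coupling of F7 with low-valent titanium (TiCl3, Zn–Cu, DME, reflux) gives (1R,3aR,4R,7R)-1,4-dimethyl-1-[(1R)-3-methyl-1-(2,4,6-trimethoxyphenyl)butyl]-7-{2-[(triethylsilyl)oxy]propan-2-yl}-1,2,3,3a,4,5,6,7-octahydroazulene F8.
- Bu4NF removes the silyl group from F8 and returns to the route at 28.

**Step 25.** Each demethylation adds a negative charge to the ring, so the third cleavage may stall; prolonged heating with thiolate may also engage the formyl groups. The fallback reverses the polarity of the cleavage and makes no new compound (F0). It sets out from 30: BCl3 with Bu4NI in CH2Cl2 at −78 → 0 °C cleaves the three methyl ethers by chelation to the neighbouring formyl oxygens (every methoxy group is ortho to a formyl group) and returns to the route at 31. The temperature is kept low because a Lewis acid endangers the tertiary alcohol and the alkene.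

## Further compounds

F1 | step 3 | rac-5,7-dimethoxy-4-(2-methylpropyl)-3,4-dihydro-2H-chromen-2-one | CC(C)CC1CC(=O)Oc2cc(OC)cc(OC)c12
F2 | step 18 | [(2R)-2-methyl-2-[(1R)-3-methyl-1-(2,4,6-trimethoxyphenyl)butyl]cyclopentylidene]hydrazine | CC(C)C[C@@H](c1c(OC)cc(OC)cc1OC)[C@@]2(C)CCCC2=NN
F3 | step 18 | 2-[(1S)-1-[(1R)-2-iodo-1-methylcyclopent-2-en-1-yl]-3-methylbutyl]-1,3,5-trimethoxybenzene | CC(C)C[C@@H](c1c(OC)cc(OC)cc1OC)[C@@]2(C)CCC=C2I
F4 | step 18 | 2-[(1R)-1-[(1R)-2-{[(2Z)-but-2-en-1-yl]oxy}-1-methylcyclopent-2-en-1-yl]-3-methylbutyl]-1,3,5-trimethoxybenzene | CC(C)C[C@@H](c1c(OC)cc(OC)cc1OC)[C@@]2(C)CCC=C2OC/C=C\C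
F5 | step 22 | (3R,6R)-3-ethynyl-2-methyl-6-[(1R,3R)-3-methyl-2-methylidene-3-[(1R)-3-methyl-1-(2,4,6-trimethoxyphenyl)butyl]cyclopentyl]heptan-2-ol | CC(C)C[C@@H](c1c(OC)cc(OC)cc1OC)[C@@]2(C)CC[C@H]([C@H](C)CC[C@H](C#C)C(C)(C)O)C2=C
F6 | step 23 | triethyl{[(3R,6R)-3-ethenyl-2-methyl-6-[(1R,3R)-3-methyl-2-methylidene-3-[(1R)-3-methyl-1-(2,4,6-trimethoxyphenyl)butyl]cyclopentyl]heptan-2-yl]oxy}silane | CC(C)C[C@@H](c1c(OC)cc(OC)cc1OC)[C@@]2(C)CC[C@H]([C@H](C)CC[C@H](C=C)C(C)(C)O[Si](CC)(CC)CC)C2=C
F7 | step 23 | (2S,5R)-5-[(1R,3R)-3-methyl-3-[(1S)-3-methyl-1-(2,4,6-trimethoxyphenyl)butyl]-2-oxocyclopentyl]-2-{2-[(triethylsilyl)oxy]propan-2-yl}hexanal | CC(C)C[C@@H](c1c(OC)cc(OC)cc1OC)[C@@]2(C)CC[C@H]([C@H](C)CC[C@H](C=O)C(C)(C)O[Si](CC)(CC)CC)C2=O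
F8 | step 23 | (1R,3aR,4R,7R)-1,4-dimethyl-1-[(1R)-3-methyl-1-(2,4,6-trimethoxyphenyl)butyl]-7-{2-[(triethylsilyl)oxy]propan-2-yl}-1,2,3,3a,4,5,6,7-octahydroazulene | CC(C)C[C@@H](c1c(OC)cc(OC)cc1OC)[C@@]1(C)CC[C@H]2C1=C[C@H](C(C)(C)O[Si](CC)(CC)CC)CC[C@H]2C
F0 | step 25 | none | none
A1 | alternative 1 | [(1S,3aR,4R,7R)-7-(2-hydroxypropan-2-yl)-1,4-dimethyl-1,2,3,3a,4,5,6,7-octahydroazulen-1-yl](2,4,6-trihydroxyphenyl)methanone | O=C(c1c(O)cc(O)cc1O)[C@@]1(C)CC[C@H]2C1=C[C@H](C(C)(C)O)CC[C@H]2C
A2 | alternative 1 | methyl 7-[(1S,3aR,4R,7R)-7-(2-hydroxypropan-2-yl)-1,4-dimethyl-1,2,3,3a,4,5,6,7-octahydroazulen-1-yl]-3,5,7-trioxoheptanoate | COC(=O)CC(=O)CC(=O)CC(=O)[C@@]1(C)CC[C@H]2C1=C[C@H](C(C)(C)O)CC[C@H]2C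
A3 | alternative 2 | guaia-1,5-dien-3-one with quaternary C4 bearing methyl and (tert-butyldimethylsilyloxy)methyl and with the C11 triethylsilyl ether | CC(C)(C)[Si](C)(C)OC[C@@]1(C)C(=O)C=C2C1=C[C@H](C(C)(C)O[Si](CC)(CC)CC)CC[C@H]2C
A4 | alternative 2 | open-chain allenyne: terminal alkyne at C1–C2, C10 methyl, C7 triethylsilyloxyisopropyl, allene C6=C5=C4 carrying methyl and (tert-butyldimethylsilyloxy)methyl on C4 | C#C[C@H](C)CC[C@@H](C(C)(C)O[Si](CC)(CC)CC)C([H])=[C@]=C(C)CO[Si](C)(C)C(C)(C)C
A5 | alternative 3 | 2-(C7′-alkyl)-3,5-dimethoxyphenol carrying the complete sesquiterpene unit with the C11 methoxymethyl ether | CC(C)C[C@@H](c1c(O)cc(OC)cc1OC)[C@@]1(C)CC[C@H]2C1=C[C@H](C(C)(C)OCOC)CC[C@H]2C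
A6 | alternative 3 | guai-5-ene C4 carbaldehyde (C7′ as CHO) with the C11 methoxymethyl ether | O=C[C@@]1(C)CC[C@H]2C1=C[C@H](C(C)(C)OCOC)CC[C@H]2C
A7 | alternative 3 | 3,5-dimethoxy-2-(trimethylsilyl)phenyl trifluoromethanesulfonate | COc1cc(OC)c([Si](C)(C)C)c(OS(=O)(=O)C(F)(F)F)c1
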